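**Plan**
- Ring labels: ring A (catechol; a1 outer C–OH, a6 inner C–OH, a5 C–O–ring B, a3 C–CH2), ring B (para-phenylene), ring C (catechol; c1 C–CH2, c4 outer C–OH, c5 inner C–OH, c6 C–O–ring D), ring D (ortho-phenylene).
- Retrosynthetic cuts, in order: the two outer catechol C–O bonds (a1–O, c4–O); the two O–CH3 bonds; the ring A–CH2CH2–ring D bridge (as C=C); the ring B–CH2CH2–ring C bridge (as C=C); the two diaryl ether C–O bonds.
- Forward: two SNAr reactions give the A–O–B and C–O–D halves; Wittig olefination and hydrogenation join ring B to ring C; nitrile reduction and McMurry coupling close the 17-membered macrocycle between rings A and D; hydrogenation and demethylation give the bis-phenol.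
- Enabling feature: the inner phenol carbon a6 lies between a5 (ether oxygen to ring B) and a1, and c5 lies between c6 (ether oxygen to ring D) and c4, so each phenol has a single ortho C–H (a1, c4) where the outer hydroxyl is introduced last.
- Stereochemistry: the target has no stereocentre; the alkene geometries of intermediates are erased by hydrogenation.

Key step: step 11

Remark: the target SMILES carries no stereodescriptor and the macrocycle is taken as conformationally mobile, so no stereocontrol is required. Both nitriles serve as latent aldehydes, so that only one formyl group is present in each Wittig partner.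

**Step 1**
Reactants: 1 3-hydroxy-4-methoxybenzonitrile; 2 4-fluorobenzaldehyde
Product: 3 3-(4-formylphenoxy)-4-methoxybenzonitrile
Conditions: K2CO3, DMF, 120 °C
Reagents that add atoms: none
Why: Nucleophilic aromatic substitution, in which the para-formyl group stabilises the Meisenheimer adduct and fluoride leaves readily, so the phenoxide of 1 should give the ring A–O–ring B ether while the nitrile stays inert.

**Step 2**
Reactants: 3 3-(4-formylphenoxy)-4-methoxybenzonitrile
Product: 4 3-[4-(hydroxymethyl)phenoxy]-4-methoxybenzonitrile
Conditions: NaBH4, MeOH/THF, 0 °C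
Reagents that add atoms: none
Why: Borohydride reduction of an aryl aldehyde is fast at 0 °C, whereas the aryl nitrile and the diaryl ether are not touched.

**Step 3**
Reactants: 4 3-[4-(hydroxymethyl)phenoxy]-4-methoxybenzonitrile
Product: 5 [4-(5-cyano-2-methoxyphenoxy)benzyl]triphenylphosphonium bromide
Conditions: PPh3·HBr, MeCN, reflux
Reagents that add atoms: triphenylphosphine hydrobromide, SMILES Br.c1ccc(cc1)P(c1ccccc1)c1ccccc1
Why: Direct phosphonium salt formation from a benzylic alcohol, in which HBr activates the para-aryloxy-stabilised benzylic position and PPh3 captures it by substitution, with water as the only co-product.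

**Step 4**
Reactants: 6 o-vanillin (2-hydroxy-3-methoxybenzaldehyde); 7 2-fluorobenzonitrile
Product: 8 2-(2-formyl-6-methoxyphenoxy)benzonitrile
Conditions: K2CO3, DMF, 130 °C
Reagents that add atoms: none
Why: Nucleophilic aromatic substitution activated by the ortho-cyano group should give the ring C–O–ring D ether, and neither aldehyde nor nitrile is enolisable or attacked by carbonate.

**Step 5**
Reactants: 5 [4-(5-cyano-2-methoxyphenoxy)benzyl]triphenylphosphonium bromide; 8 2-(2-formyl-6-methoxyphenoxy)benzonitrile
Product: 9 3-(4-{2-[2-(2-cyanophenoxy)-3-methoxyphenyl]ethenyl}phenoxy)-4-methoxybenzonitrile (E/Z mixture)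
Conditions: K2CO3, 18-crown-6 (cat.), CH2Cl2, reflux
Reagents that add atoms: none
Why: Wittig olefination under solid–liquid phase-transfer conditions, where the semi-stabilised benzylic ylide adds only to the single aldehyde present and the E/Z mixture is acceptable because the alkene is saturated next.

**Step 6**
Reactants: 9 stilbene dinitrile (E/Z mixture)
Product: 10 3-(4-{2-[2-(2-cyanophenoxy)-3-methoxyphenyl]ethyl}phenoxy)-4-methoxybenzonitrile
Conditions: H2 (1 atm), 10% Pd/C, EtOAc, rt, stopped after one equivalent of H2
Reagents that add atoms: none
Why: Heterogeneous catalytic hydrogenation saturates a stilbene far faster than it reduces aryl nitriles in a neutral solvent at atmospheric pressure, giving the flexible bibenzyl needed for ring closure.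

**Step 7**
Reactants: 10 bibenzyl dinitrile
Product: 11 3-(4-{2-[2-(2-formylphenoxy)-3-methoxyphenyl]ethyl}phenoxy)-4-methoxybenzaldehyde
Conditions: iBu2AlH (2.5 equiv), CH2Cl2, −78 to 0 °C; then 1 M HCl
Reagents that add atoms: water, SMILES O
Why: Partial reduction of nitriles, in which each nitrile accepts one hydride to give an N-aluminated aldimine that resists further reduction at low temperature and is hydrolysed to the aldehyde on acidic work-up.

**Step 8**
Reactants: 11 bibenzyl dialdehyde
Product: 12 macrocyclic stilbene dimethyl ether (ring A–CH=CH–ring D; geometry undefined, Z expected)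
Conditions: TiCl4, Zn, pyridine, THF, reflux, slow addition of 11 (high dilution)
Reagents that add atoms: none
Why: McMurry reductive coupling, in which low-valent titanium made from TiCl4 and Zn couples the two aldehydes through a titanium pinacolate and deoxygenates it to the alkene, slow addition favouring closure of the 17-membered ring over oligomerisation.

**Step 9**
Reactants: 12 macrocyclic stilbene dimethyl ether
Product: 13 macrocyclic bis(bibenzyl) dimethyl ether
Conditions: H2 (1 atm), 10% Pd/C, EtOAc/MeOH, rt
Reagents that add atoms: none
Why: Catalytic hydrogenation of the cyclic stilbene removes the alkene geometry, and the methyl and diaryl ethers are inert to it.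

**Step 10**
Reactants: 13 macrocyclic bis(bibenzyl) dimethyl ether
Product: 14 dideoxy macrocycle (bis-phenol, one OH on ring A at a6 and one on ring C at c5)
Conditions: BBr3, CH2Cl2, −78 °C to rt; then H2O
Reagents that add atoms: none
Why: Lewis-acid ether cleavage, in which boron binds each methoxy oxygen and bromide attacks the methyl group by SN2, while the diaryl ethers offer no sp3 carbon and survive.

**Step 11**
Reactants: 14 dideoxy macrocycle (bis-phenol)
Product: 16 target tetraphenol CNP0114693.0, via macrocyclic bis-ortho-quinone 15 (not isolated)
Conditions: IBX (2.4 equiv), DMF, rt, argon; then aq. Na2S2O4, same flask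
Reagents that add atoms: 2-iodoxybenzoic acid (IBX), SMILES O=C1OI(O)(=O)c2ccccc12
Why: Each phenol oxygen of 14 binds the pentavalent iodine of IBX, an iodine-bound oxygen is passed intramolecularly to the adjacent ring carbon as iodine falls to the trivalent state, and the catechol-type iodine ester collapses to the ortho-quinone and 2-iodobenzoic acid. The closest known reaction type is the regioselective IBX ortho-oxygenation of electron-rich phenols to ortho-quinones followed by reductive work-up to catechols. No ring is closed and no stereocentre is formed; the two new bonds are a1–O on ring A and c4–O on ring C. The step needs ortho rather than para oxygenation, which the intramolecular transfer from the bound phenoxide ensures, and it needs the free ortho C–H (a1, c4) to win over the aryloxy-bearing ortho carbon (a5, c6). That second preference rests on a5 and c6 being the more congested carbons and on their ether oxygens, shared with rings B and D, being weaker donors than the methoxy group that is known to draw this reagent to an ipso carbon. Rings B and D have no hydroxyl and cannot bind the reagent, room temperature avoids benzylic oxidation, and immediate Na2S2O4 reduction releases the tetraphenol before the quinones can tautomerise or add nucleophiles.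

**Compound list**
1 | 3-hydroxy-4-methoxybenzonitrile | COc1ccc(C#N)cc1O | starting material
2 | 4-fluorobenzaldehyde | O=Cc1ccc(F)cc1 | starting material
3 | 3-(4-formylphenoxy)-4-methoxybenzonitrile | COc1ccc(C#N)cc1Oc1ccc(C=O)cc1 | intermediate
4 | 3-[4-(hydroxymethyl)phenoxy]-4-methoxybenzonitrile | COc1ccc(C#N)cc1Oc1ccc(CO)cc1 | intermediate
5 | [4-(5-cyano-2-methoxyphenoxy)benzyl]triphenylphosphonium bromide | COc1ccc(C#N)cc1Oc1ccc(C[P+](c2ccccc2)(c2ccccc2)c2ccccc2)cc1.[Br-] | intermediate
6 | o-vanillin (2-hydroxy-3-methoxybenzaldehyde) | COc1cccc(C=O)c1O | starting material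
7 | 2-fluorobenzonitrile | N#Cc1ccccc1F | starting material
8 | 2-(2-formyl-6-methoxyphenoxy)benzonitrile | COc1cccc(C=O)c1Oc1ccccc1C#N | intermediate
9 | 3-(4-{2-[2-(2-cyanophenoxy)-3-methoxyphenyl]ethenyl}phenoxy)-4-methoxybenzonitrile (E/Z mixture) | COc1ccc(C#N)cc1Oc1ccc(C=Cc2cccc(OC)c2Oc2ccccc2C#N)cc1 | intermediate
10 | 3-(4-{2-[2-(2-cyanophenoxy)-3-methoxyphenyl]ethyl}phenoxy)-4-methoxybenzonitrile | COc1ccc(C#N)cc1Oc1ccc(CCc2cccc(OC)c2Oc2ccccc2C#N)cc1 | intermediate
11 | 3-(4-{2-[2-(2-formylphenoxy)-3-methoxyphenyl]ethyl}phenoxy)-4-methoxybenzaldehyde | COc1ccc(C=O)cc1Oc1ccc(CCc2cccc(OC)c2Oc2ccccc2C=O)cc1 | intermediate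
12 | macrocyclic stilbene dimethyl ether (alkene geometry undefined) | COc1ccc2cc1Oc1ccc(cc1)CCc1cccc(OC)c1Oc1ccccc1C=C2 | intermediate
13 | macrocyclic bis(bibenzyl) dimethyl ether | COc1ccc2cc1Oc1ccc(cc1)CCc1cccc(OC)c1Oc1ccccc1CC2 | intermediate
14 | dideoxy macrocycle (bis-phenol) | Oc1ccc2cc1Oc1ccc(cc1)CCc1cccc(O)c1Oc1ccccc1CC2 | intermediate
15 | macrocyclic bis-ortho-quinone (not isolated) | O=C1C=C2C=C(C1=O)Oc1ccc(cc1)CCC1=C(Oc3ccccc3CC2)C(=O)C(=O)C=C1 | intermediate
16 | CNP0114693.0 | Oc1cc2cc(c1O)Oc1ccc(cc1)CCc1ccc(O)c(O)c1Oc1ccccc1CC2 | target

**Step count**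
Total steps: 11. Longest linear sequence: 10 (steps 1–3 and 5–11, from compound 1).

**Steps most likely to fail**

Step 11. Oxygen may be transferred to the aryloxy-bearing ortho carbon instead of the free ortho C–H, the course this reagent takes with 2-methoxyphenols. That would expel ring B or ring D as a phenol and open the macrocycle. The quinones may also over-oxidise or decompose before reduction. The fallback sets out from 14 and uses a carbon electrophile that can only enter at an ortho C–H. Magnesium-mediated ortho-formylation (MgCl2, Et3N, paraformaldehyde, MeCN, reflux) should give the macrocyclic bis-salicylaldehyde F1, formylated at a1 and c4. Dakin oxidation of F1 (H2O2, aqueous NaOH, THF, 0 °C, degassed, then acidification) converts each ortho-hydroxyaryl aldehyde into the aryl formate and hydrolyses it to the catechol, returning to the route at 16.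

Step 8. Intermolecular carbonyl coupling may outrun ring closure, or the reaction may stall at the pinacol stage. The fallback sets out from 11 and replaces the reductive carbonyl coupling by a reductive coupling of two benzylic halides. NaBH4 reduction gives the acyclic diol F2, and PBr3 in CH2Cl2 gives the acyclic bis(benzylic bromide) F3. Intramolecular Wurtz coupling of F3 with sodium and catalytic tetraphenylethene in THF at high dilution should form the saturated bridge directly and rejoin the route at 13, so that 12 and step 9 are no longer needed.

Step 4. The phenoxide of o-vanillin is chelated, electron-poor and flanked on both sides, so substitution may be sluggish and the aldehyde may degrade at the temperature required. The fallback sets out from 6 and forms the ether only after the formyl group has been used. Wittig reaction of 6 with the ylide from 5 (KOtBu, 2.2 equiv, THF, 0 °C to rt) gives the hydroxystilbene nitrile F4. Hydrogenation (H2, Pd/C, EtOAc) gives the hydroxybibenzyl nitrile F5, whose electron-rich phenoxide should displace fluoride from 7 (K2CO3, DMF, 120 °C). This rejoins the route at 10 and bypasses 8 and 9.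

**Further compounds**
F1 | step 11 | macrocyclic bis-salicylaldehyde (CHO at a1 and c4 of 14) | O=Cc1cc2cc(c1O)Oc1ccc(cc1)CCc1ccc(C=O)c(O)c1Oc1ccccc1CC2
F2 | step 8 | acyclic diol [4-methoxy-3-(4-{2-[2-(2-(hydroxymethyl)phenoxy)-3-methoxyphenyl]ethyl}phenoxy)phenyl]methanol | COc1ccc(CO)cc1Oc1ccc(CCc2cccc(OC)c2Oc2ccccc2CO)cc1
F3 | step 8 | acyclic bis(benzylic bromide) | COc1ccc(CBr)cc1Oc1ccc(CCc2cccc(OC)c2Oc2ccccc2CBr)cc1
F4 | step 4 | 3-{4-[2-(2-hydroxy-3-methoxyphenyl)ethenyl]phenoxy}-4-methoxybenzonitrile (E/Z mixture) | COc1ccc(C#N)cc1Oc1ccc(C=Cc2cccc(OC)c2O)cc1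
F5 | step 4 | 3-{4-[2-(2-hydroxy-3-methoxyphenyl)ethyl]phenoxy}-4-methoxybenzonitrile | COc1ccc(C#N)cc1Oc1ccc(CCc2cccc(OC)c2O)cc1
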